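## The problem

Target 17 is a 1-aryltetralin lignan. Ring A (C4a–C8a, OMe at C6, OH at C7) is fused to the saturated ring B (C1–C4, C4a, C8a); C1 carries a 4-hydroxy-3-methoxyphenyl group, and C2 and C3 each carry a hydroxymethyl group (C9 on C2, C9′ on C3). The three contiguous stereocentres are (1R,2S,3R) in tetralin locants: the aryl group is trans to the C2 arm and the two hydroxymethyl groups are cis. That is the pattern of a cis-fused C9–O–C9′ lactone, not the all-trans pattern of isolariciresinol. C2 can govern both neighbours: a chair-like closure of ring B at C1–C8a places the aryl group pseudo-equatorial and trans to C9, and C3, while it is α to a lactone carbonyl, is epimerisable and settles cis. Only C2 therefore needs absolute control. The two phenols cannot be exposed to one-electron oxidants, the cinnamyl C–O bond of any open-chain precursor is acid-labile, and C3 can no longer be corrected once the lactone has been reduced. The enabling feature is that C2–C3 joins the β-carbons of two guaiacylpropane units while C1–C8a joins the α-carbon of one to the ring of the other. If O9 is acylated by C9′ and C3 is made a malonate carbon, a radical at C3 faces the C1=C2 styrene for 5-exo closure of the lactone, and the C1 centre so formed faces C8a, para to OMe, for closure of ring B.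

## Retrosynthesis

**17 from 16 and 15.** No skeletal bond is cut. The two O–benzyl bonds of 16 are added, and the two primary alcohols are tied back to lactone 15 (C9–O–C9′=O). A lactone is preferred to an open diester because it is the only arrangement in which the C2/C3 cis relation is the thermodynamic one and can be reached by equilibration at C3. Benzyl is chosen because it survives oxidant, hydroxide and hydride and leaves in a neutral last step. The forward reactions (LiAlH4, then H2 over Pd/C) must not touch C3 once the carbonyl is gone.

**15 from 12.** A carboxyl carbon is added back at C3, which becomes a quaternary malonate carbon carrying the tether carbonyl (in the lactone) and the carbonyl of a (−)-8-phenylmenthyl ester. The extra carboxyl is what makes C3 oxidisable to a radical, and the chiral ester is what differentiates its faces; the price is an excision step. Cleavage of a neopentyl 8-phenylmenthyl ester by an external nucleophile is not relied on. Instead the forward step removes the tether carbonyl as CO2 after hydroxide has opened the lactone, and the freed C9 hydroxyl expels the auxiliary by lactonisation. The auxiliary carbonyl thus ends as the lactone carbonyl of 15; C3 loses its configuration and regains it under base as the cis isomer.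

**12 from 11.** C2–C3 and C1–C8a are cut together. Cutting C1–C8a alone would leave a 2,3-disubstituted butyrolactone whose two stereocentres must be made separately; cutting C2–C3 alone brings no simplification. The double cut opens both rings and leaves the mixed malonate 11, in which the only stereochemical information is the auxiliary. The forward reaction has to generate the C3 radical at the only enolisable 1,3-dicarbonyl C–H (Mn(OAc)3), close 5-exo, close ring B para to OMe, and discriminate the faces of the radical.

**11 from 10 and 3.** The C9–O ester bond is cut, giving malonic half-ester 10 and allylic alcohol 3. Placing this bond last keeps the acid-labile cinnamyl unit out of all earlier steps. The forward reaction is a carbodiimide esterification under neutral conditions.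

**10 from 8 and 9; 8 from 5 and 6; 5 from 4.** The auxiliary ester C–O bond of 10 is cut to alcohol 9 and an acyl donor. The 5-benzyl Meldrum's acid 8 is chosen because its alcoholysis gives the half-ester directly, with the second carboxyl unmasked in the same step. The C3–C4 bond is then cut to aldehyde 5 and Meldrum's acid 6; a reductive Knoevenagel alkylation guarantees a single benzyl group on the malonate carbon, which alkylation with a benzyl halide does not. Aldehyde 5 is the benzyl ether of vanillin 4.

**3 from 2 and 1.** The allylic alcohol is taken back to the ester oxidation level. Ferulic acid 1 already has the E alkene and the guaiacyl pattern; one benzylation covers phenol and acid to give 2, which i-Bu2AlH should reduce in 1,2 fashion.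

## Roads not taken

**Alternative 1:** Ring A is absent when the stereocentres are set. The cut is at C1–aryl and C8–C8a. An arylcopper reagent (ArMgBr, CuBr·SMe2, Me3SiCl) would add to C1 of the lactone-fused cyclohexenone A1 from the face away from the lactone, and the silyl enol ether so formed would add at C8a to an alkoxy enone in the same flask, giving the 1-aryl cyclohexanone A2.
- Merits: the C2/C3 cis relation and the absolute configuration are carried by a menthyloxy acetal lactone before the key step, and anti conjugate addition to such a bicyclic enone is a dependable way to set C1. In this respect the road is better than the radical plan, whose induction rests on a remote ester auxiliary.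
- Weak points: A2 still lacks an aromatic ring A. An aldol condensation, a dehydrogenation, differentiation of the two ring A oxygens and reduction of the acetal lactone must follow. The one-flask capture of the enol ether adds an uncontrolled centre at C8a and a chemoselectivity question.
- Comparison: for a target whose ring A is a plain guaiacyl unit, building that ring from aliphatic carbon costs many more steps than the sequence from 1 to 17. Against the better stereocontrol, the chosen plan sets the fact that both aromatic rings arrive intact and ring B closes in one step.

**Alternative 2:** The cut is at C1–C2 and C2–C3. C2 would be added across the double bond of indene A3 by asymmetric cyclopropanation with a diazoacetate (CuOTf, chiral bis(oxazoline)), giving the exo ester A4; ring B would arise later by cleavage of the bond shared by the two small rings.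
- Merits: the chiral controller is catalytic, no auxiliary and no oxidant are needed, and face selection on a flat, rigid indene is usually good. On economy of the stereo-inducing element this road beats the chosen plan.
- Weak points: the alkene of A3 is trisubstituted and gives a quaternary cyclopropane carbon, a demanding case. In A4 the acceptor sits on C2, so the polarised bonds are C1–C2 and C2–C3, the bonds just made, whereas ring expansion needs cleavage of C1–C3, which has no comparable driving force. The pendant aryl group at C1 and the hydrogen at C3 remain to be introduced stereoselectively, so the key step fixes only C2 in its final form.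
- Comparison: the chosen cascade uses a stoichiometric auxiliary but delivers the whole carbon skeleton with C1 and C2 fixed.

**Alternative 3:** The cut is at C1–C2 only. The benzhydrol A5, an (R)-β-benzyl-γ-butyrolactone whose benzyl ring carries the second aryl unit as an ortho diarylcarbinol, would be O-silylated at the lactone enolate and ionised. The silyloxy-stabilised p-quinone methide cation at C1 is then attacked by the ketene acetal carbon C2, closing ring B and giving A6.
- Merits: this is closed-shell chemistry on a substrate whose C3 centre is already in place. The tether forces the new bond at C2 to be cis to the C3 substituent, so the cis-fused lactone is the direct kinetic product and no auxiliary has to be removed. In predictability of the C2/C3 relation and in the absence of an oxidant this road is at least as good as the chosen one, probably better.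
- Weak points: A5 needs an ortho-functionalised arene and a separately made enantiopure lactone, so the precursor is longer. Only one ring and one bond form in the key step. The configuration at C1 depends on an open transition state at a diaryl cation, and the carbinol must be ionised without protodesilylation of the ketene acetal.
- Comparison: against the higher reliability of this road, the chosen plan sets its convergence: two C–C bonds, both rings and all three centres from an ester assembled in six steps from four commercial compounds, without ortho-functionalisation.

Key step: step 7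

Assumption: the malonyl radical of 11 is taken to react through the dipole-opposed rotamer in which the auxiliary carbonyl is syn to the C4 benzyl group, so that the phenyl ring of (−)-8-phenylmenthol covers the face leading to the unwanted series; if the sense were the reverse, the commercial antipodal auxiliary would be used in the same sequence.

## Route

Step 1
Reactants: 1 ferulic acid, (E)-3-(4-hydroxy-3-methoxyphenyl)prop-2-enoic acid
Product: 2 benzyl (E)-3-[4-(benzyloxy)-3-methoxyphenyl]prop-2-enoate
Conditions: BnBr (2.3 equiv), K2CO3 (3 equiv), DMF, 60 °C
Reagents that add atoms: benzyl bromide, BrCc1ccccc1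
Why: Williamson O-alkylation of the phenoxide and SN2 esterification of the carboxylate in one operation; the E alkene is not affected.

Step 2
Reactants: 2 benzyl (E)-3-[4-(benzyloxy)-3-methoxyphenyl]prop-2-enoate
Product: 3 (E)-3-[4-(benzyloxy)-3-methoxyphenyl]prop-2-en-1-ol (4-O-benzylconiferyl alcohol)
Conditions: i-Bu2AlH (2.5 equiv), CH2Cl2, −78 to 0 °C; aq. potassium sodium tartrate
Reagents that add atoms: none
Why: 1,2-Reduction of an α,β-unsaturated ester by i-Bu2AlH gives the allylic alcohol without conjugate reduction; the benzyl alcohol released is removed on purification.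

Step 3
Reactants: 4 vanillin, 4-hydroxy-3-methoxybenzaldehyde
Product: 5 4-(benzyloxy)-3-methoxybenzaldehyde
Conditions: BnBr (1.1 equiv), K2CO3 (1.5 equiv), DMF, 25 °C
Reagents that add atoms: benzyl bromide, BrCc1ccccc1
Why: Williamson ether synthesis on an acidic phenol; the aldehyde is inert to carbonate.

Step 4
Reactants: 5 4-(benzyloxy)-3-methoxybenzaldehyde; 6 Meldrum's acid, 2,2-dimethyl-1,3-dioxane-4,6-dione
Product: 8 5-[4-(benzyloxy)-3-methoxybenzyl]-2,2-dimethyl-1,3-dioxane-4,6-dione, via arylidene Meldrum's acid 7 (not isolated)
Conditions: Hantzsch ester (diethyl 2,6-dimethyl-1,4-dihydropyridine-3,5-dicarboxylate, 1.05 equiv), L-proline (10 mol %), EtOH, 25 °C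
Reagents that add atoms: none
Why: Knoevenagel condensation followed in the same flask by transfer hydrogenation of the strongly electrophilic alkylidene by the Hantzsch ester (reductive alkylation); exactly one benzyl group is introduced.

Step 5
Reactants: 8 5-[4-(benzyloxy)-3-methoxybenzyl]-2,2-dimethyl-1,3-dioxane-4,6-dione; 9 (−)-8-phenylmenthol, (1R,2S,5R)-5-methyl-2-(2-phenylpropan-2-yl)cyclohexan-1-ol
Product: 10 2-[4-(benzyloxy)-3-methoxybenzyl]malonic acid mono-[(1R,2S,5R)-8-phenylmenthyl] ester (both epimers at the malonate carbon)
Conditions: 8 (1.1 equiv), toluene, 100 °C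
Reagents that add atoms: none
Why: Thermal alcoholysis of a Meldrum's acid derivative (ring-opening acylation with loss of acetone) gives the malonic half-ester directly. The malonate carbon forms as an epimeric mixture, which is of no consequence because it becomes the planar radical of step 7.

Step 6
Reactants: 10 malonic half-ester; 3 (E)-3-[4-(benzyloxy)-3-methoxyphenyl]prop-2-en-1-ol
Product: 11 (E)-3-[4-(benzyloxy)-3-methoxyphenyl]prop-2-en-1-yl (1R,2S,5R)-8-phenylmenthyl 2-[4-(benzyloxy)-3-methoxybenzyl]malonate (both epimers at the malonate carbon)
Conditions: DCC (1.1 equiv), DMAP (0.1 equiv), CH2Cl2, 0 to 25 °C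
Reagents that add atoms: none
Why: Steglich esterification; the neutral conditions spare the ionisation-prone cinnamyl alcohol and the E alkene.

Step 7
Reactants: 11 mixed malonate
Product: 12 (1R,2S,5R)-8-phenylmenthyl (3aS,9R,9aS)-7-(benzyloxy)-9-[4-(benzyloxy)-3-methoxyphenyl]-6-methoxy-3-oxo-1,3,9,9a-tetrahydronaphtho[2,3-c]furan-3a(4H)-carboxylate (tetralin locants 1R,2S,3S; cis-fused lactone, auxiliary ester angular at C3, aryl trans to C9)
Conditions: Mn(OAc)3·2H2O (2.2 equiv), Cu(OAc)2·H2O (0.5 equiv), degassed AcOH (0.03 M), 70 °C
Reagents that add atoms: none
Why: Mn(OAc)3 enolises the α-benzylmalonate and electron transfer within the manganese enolate gives the electrophilic C3 malonyl radical; the closest known reactions are the Mn(OAc)3/Cu(OAc)2 lactonisation of allylic malonates and the Mn(OAc)3 tetralin annulation of benzylmalonates with alkenes, merged here in one substrate. Ring 1 (lactone): the radical adds 5-exo-trig to C2 of the electron-rich styrene through the s-cis ester rotamer, which places the odd electron at the stabilised benzylic C1. Ring 2 (ring B): C1 bonds to C8a of the vanillyl ring in a six-membered ortho closure (6-endo with respect to the C4a–C8a bond), either as the radical followed by oxidation of the cyclohexadienyl radical by divalent copper, or after oxidation to the p-alkoxybenzyl cation as a Friedel–Crafts closure; both paths give the same rearomatised product and consume two Mn(OAc)3. C3 is set by the face of the planar radical that the alkene reaches: the phenyl ring of the 8-phenylmenthyl group stacks over one face of the malonyl π system and the tethered alkene enters from the other. C2 is set in the same bond formation; the styryl arm is expected to go anti to the bulky auxiliary ester and therefore syn to the benzyl group, the arrangement from which a cis-fused ring B follows. C1 is set in the second closure by a chair-like transition state with the aryl group pseudo-equatorial, trans to the C2–C9 bond. The step needs face selectivity at C3 (auxiliary), 5-exo over 6-endo regiochemistry (benzylic radical, short ester tether) and attack para to OMe rather than at the hindered position between CH2 and OMe; the benzyl ethers keep both phenols away from the oxidant, and the quaternary C3 of 12 excludes a second enolisation.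

Step 8
Reactants: 12 cascade product
Product: 15 (3aR,9R,9aS)-7-(benzyloxy)-9-[4-(benzyloxy)-3-methoxyphenyl]-6-methoxy-3a,4,9,9a-tetrahydronaphtho[2,3-c]furan-3(1H)-one (tetralin locants 1R,2S,3R; cis-fused lactone), via sodium hydroxy carboxylate 13 (not isolated), via hydroxy ester 14 (not isolated)
Conditions: NaOH (1.05 equiv), DMSO–H2O (20:1), 25 °C, then 150 °C; cool, NaOMe (0.2 equiv), MeOH, 50 °C; aq. HCl (1 M)
Reagents that add atoms: none
Why: Hydroxide opens the lactone, the only carbonyl of 12 accessible to an external nucleophile, and the malonate half-ester carboxylate 13 loses CO2 in hot wet DMSO as in the second stage of a Krapcho dealkoxycarbonylation. The freed C9 hydroxyl of 14 then displaces 8-phenylmenthol from the ester, whose α-carbon is no longer quaternary, by lactonisation, so the auxiliary carbonyl becomes the lactone carbonyl. Methoxide equilibrates C3 through the ester or lactone enolate, and the cis-fused lactone is the thermodynamic sink of this ring system (the base-induced trans to cis isomerisation is known for aryltetralin lactones of the conidendrin type); C1 and C2 are not acidic and keep their configuration.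

Step 9
Reactants: 15 cis-fused lactone
Product: 16 [(1R,2S,3R)-7-(benzyloxy)-1-[4-(benzyloxy)-3-methoxyphenyl]-6-methoxy-1,2,3,4-tetrahydronaphthalene-2,3-diyl]dimethanol
Conditions: LiAlH4 (2 equiv), THF, 0 to 25 °C; H2O, aq. NaOH
Reagents that add atoms: none
Why: Hydride reduction of a γ-lactone to the 1,4-diol; addition to the carbonyl at 0 °C is faster than enolisation, so C3 keeps the cis configuration, and aryl benzyl ethers are inert to LiAlH4.

Step 10
Reactants: 16 dibenzyl ether diol
Product: 17 (1R,2S,3R)-1-(4-hydroxy-3-methoxyphenyl)-2,3-bis(hydroxymethyl)-6-methoxy-1,2,3,4-tetrahydronaphthalen-7-ol, equivalently (6R,7S,8R)-8-(4-hydroxy-3-methoxyphenyl)-6,7-bis(hydroxymethyl)-3-methoxy-5,6,7,8-tetrahydronaphthalen-2-ol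
Conditions: H2 (1 atm), 10% Pd/C, EtOAc–MeOH, 25 °C
Reagents that add atoms: none
Why: Hydrogenolysis of the two aryl benzyl ethers; the primary alcohols are not benzylic and the diarylmethine C1 carries no heteroatom, so nothing else is cleaved and no stereocentre is touched.

## Compound list

1 | ferulic acid, (E)-3-(4-hydroxy-3-methoxyphenyl)prop-2-enoic acid | COc1cc(/C=C/C(=O)O)ccc1O | starting material
2 | benzyl (E)-3-[4-(benzyloxy)-3-methoxyphenyl]prop-2-enoate | COc1cc(/C=C/C(=O)OCc2ccccc2)ccc1OCc1ccccc1 | intermediate
3 | (E)-3-[4-(benzyloxy)-3-methoxyphenyl]prop-2-en-1-ol | COc1cc(/C=C/CO)ccc1OCc1ccccc1 | intermediate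
4 | vanillin, 4-hydroxy-3-methoxybenzaldehyde | COc1cc(C=O)ccc1O | starting material
5 | 4-(benzyloxy)-3-methoxybenzaldehyde | COc1cc(C=O)ccc1OCc1ccccc1 | intermediate
6 | Meldrum's acid, 2,2-dimethyl-1,3-dioxane-4,6-dione | CC1(C)OC(=O)CC(=O)O1 | starting material
7 | 5-[4-(benzyloxy)-3-methoxybenzylidene]-2,2-dimethyl-1,3-dioxane-4,6-dione | COc1cc(C=C2C(=O)OC(C)(C)OC2=O)ccc1OCc1ccccc1 | intermediate (not isolated)
8 | 5-[4-(benzyloxy)-3-methoxybenzyl]-2,2-dimethyl-1,3-dioxane-4,6-dione | COc1cc(CC2C(=O)OC(C)(C)OC2=O)ccc1OCc1ccccc1 | intermediate
9 | (−)-8-phenylmenthol, (1R,2S,5R)-5-methyl-2-(2-phenylpropan-2-yl)cyclohexan-1-ol | O[C@@H]1C[C@H](C)CC[C@H]1C(C)(C)c1ccccc1 | starting material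
10 | 2-[4-(benzyloxy)-3-methoxybenzyl]malonic acid mono-[(1R,2S,5R)-8-phenylmenthyl] ester, both epimers at the malonate carbon | COc1cc(CC(C(=O)O)C(=O)O[C@@H]2C[C@H](C)CC[C@H]2C(C)(C)c2ccccc2)ccc1OCc1ccccc1 | intermediate
11 | (E)-3-[4-(benzyloxy)-3-methoxyphenyl]prop-2-en-1-yl (1R,2S,5R)-8-phenylmenthyl 2-[4-(benzyloxy)-3-methoxybenzyl]malonate, both epimers at the malonate carbon | COc1cc(/C=C/COC(=O)C(Cc2ccc(OCc3ccccc3)c(OC)c2)C(=O)O[C@@H]2C[C@H](C)CC[C@H]2C(C)(C)c2ccccc2)ccc1OCc1ccccc1 | intermediate
12 | (1R,2S,5R)-8-phenylmenthyl (3aS,9R,9aS)-7-(benzyloxy)-9-[4-(benzyloxy)-3-methoxyphenyl]-6-methoxy-3-oxo-1,3,9,9a-tetrahydronaphtho[2,3-c]furan-3a(4H)-carboxylate | COc1cc([C@@H]2c3cc(OCc4ccccc4)c(OC)cc3C[C@@](C(=O)O[C@@H]5C[C@H](C)CC[C@H]5C(C)(C)c5ccccc5)(C(=O)OC7)[C@H]27)ccc1OCc1ccccc1 | intermediate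
13 | sodium salt of the ring-opened hydroxy acid of 12 (tetralin locants 1R,2S,3S; C3 carries CO2Na and the auxiliary ester, C2 the free CH2OH) | COc1cc([C@@H]2c3cc(OCc4ccccc4)c(OC)cc3C[C@@](C(=O)O[C@@H]5C[C@H](C)CC[C@H]5C(C)(C)c5ccccc5)(C(=O)[O-])[C@H]2CO)ccc1OCc1ccccc1.[Na+] | intermediate (not isolated)
14 | (1R,2S,5R)-8-phenylmenthyl (1R,2S)-7-(benzyloxy)-1-[4-(benzyloxy)-3-methoxyphenyl]-2-(hydroxymethyl)-6-methoxy-1,2,3,4-tetrahydronaphthalene-3-carboxylate, both C3 epimers (tetralin locants) | COc1cc([C@@H]2c3cc(OCc4ccccc4)c(OC)cc3CC(C(=O)O[C@@H]5C[C@H](C)CC[C@H]5C(C)(C)c5ccccc5)[C@H]2CO)ccc1OCc1ccccc1 | intermediate (not isolated)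
15 | (3aR,9R,9aS)-7-(benzyloxy)-9-[4-(benzyloxy)-3-methoxyphenyl]-6-methoxy-3a,4,9,9a-tetrahydronaphtho[2,3-c]furan-3(1H)-one | COc1cc([C@@H]2c3cc(OCc4ccccc4)c(OC)cc3C[C@@H](C(=O)OC7)[C@H]27)ccc1OCc1ccccc1 | intermediate
16 | [(1R,2S,3R)-7-(benzyloxy)-1-[4-(benzyloxy)-3-methoxyphenyl]-6-methoxy-1,2,3,4-tetrahydronaphthalene-2,3-diyl]dimethanol | COc1cc([C@@H]2c3cc(OCc4ccccc4)c(OC)cc3C[C@@H](CO)[C@H]2CO)ccc1OCc1ccccc1 | intermediate
17 | (6R,7S,8R)-8-(4-hydroxy-3-methoxyphenyl)-6,7-bis(hydroxymethyl)-3-methoxy-5,6,7,8-tetrahydronaphthalen-2-ol | COc1cc([C@@H]2c3cc(O)c(OC)cc3C[C@@H](CO)[C@H]2CO)ccc1O | target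

## Step count and risks

Total step count: 10. Longest linear sequence: 8 steps (steps 3, 4, 5, 6, 7, 8, 9, 10, from vanillin 4 to 17); the ferulic acid branch (steps 1 and 2) joins at step 6.

**Step 7 (key step).** Three things can go wrong.
- Premature oxidation of the p-alkoxybenzylic C1 radical and capture of the cation by acetate before ring B closes; this is the most likely failure.
- Incomplete face discrimination by the auxiliary. This costs material but not purity, because the diastereomers of 12 still carry the auxiliary and can be separated.
- The first closure placing the styryl arm trans to the benzyl group. This would stall the cascade or lead to a trans-fused diastereomer, which must be separated at the stage of 12 because it would lead to the antipodal series after step 8.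

Fallback: stage the two ring closures. Starting from 11, the oxidation is run with Mn(OAc)3/Cu(OAc)2 in AcOH containing KOAc at lower temperature, so that the first ring closes and the benzylic position is deliberately trapped, giving the monocyclic lactone benzylic acetate F1. F1 is then ionised with BF3·OEt2 in CH2Cl2 at −40 °C, and intramolecular Friedel–Crafts alkylation para to OMe closes ring B with the aryl group pseudo-equatorial. The sequence returns to the route at 12.

**Step 8.** The carboxylate may resist decarboxylation, or lactonisation onto the hindered auxiliary ester may be slow. The result would be incomplete release of the auxiliary and a mixture of C3 epimers in open and closed forms.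

Fallback: excise the tether carbonyl reductively instead of as CO2. Starting from 12, i-Bu2AlH (1.2 equiv, CH2Cl2, −78 °C) should reduce only the lactone carbonyl (the auxiliary ester is too hindered), giving the lactol F2. NaOMe in MeOH then removes the masked formyl carbon by retro-Claisen cleavage as methyl formate and gives hydroxy ester 14. Under the same conditions 14 epimerises and lactonises with loss of 8-phenylmenthol, returning to the route at 15.

**Step 5.** Acylation of the hindered secondary alcohol 9 by 8 may be slow at a temperature at which the malonic half-acid begins to decarboxylate.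

Fallback: reverse the order of the two esterifications. Starting from 8 and 3, alcoholysis with the unhindered allylic alcohol 3 (toluene, 90 °C) gives the coniferyl hydrogen malonate F3. F3 is then coupled with 9 by DCC/DMAP (the ketene formed from a malonic half-acid acylates hindered alcohols readily), returning to the route at 11 and bypassing steps 5 and 6.

## Further compounds

F1 | step 7 | (1R,2S,5R)-8-phenylmenthyl 4-{acetoxy[4-(benzyloxy)-3-methoxyphenyl]methyl}-3-[4-(benzyloxy)-3-methoxybenzyl]-2-oxotetrahydrofuran-3-carboxylate, ring carbons configured as in 12, acetate carbon as a mixture | COc1cc(C(OC(C)=O)[C@@H]2COC(=O)[C@@]2(Cc2ccc(OCc3ccccc3)c(OC)c2)C(=O)O[C@@H]2C[C@H](C)CC[C@H]2C(C)(C)c2ccccc2)ccc1OCc1ccccc1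
F2 | step 8 | lactol of 12 (lactone C=O reduced to CH(OH), both anomers, other centres as in 12) | COc1cc([C@@H]2c3cc(OCc4ccccc4)c(OC)cc3C[C@@](C(=O)O[C@@H]5C[C@H](C)CC[C@H]5C(C)(C)c5ccccc5)(C(O)OC7)[C@H]27)ccc1OCc1ccccc1
F3 | step 5 | 2-[4-(benzyloxy)-3-methoxybenzyl]malonic acid mono-{(E)-3-[4-(benzyloxy)-3-methoxyphenyl]prop-2-en-1-yl} ester, racemic | COc1cc(/C=C/COC(=O)C(Cc2ccc(OCc3ccccc3)c(OC)c2)C(=O)O)ccc1OCc1ccccc1
A1 | alternative 1 | cis-fused 3-[(1R,2S,5R)-menthyloxy]-3a,4-dihydro-2-benzofuran-1,5(3H,7aH)-dione (lactone-fused cyclohexenone) | O=C1C[C@@H]([C@H](O[C@@H]6C[C@H](C)CC[C@H]6C(C)C)O5)[C@H](C=C1)C5=O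
A2 | alternative 1 | 1-aryl cyclohexanone with the ring A side chain at C8a and the cis-fused menthyloxy lactone | COc1cc([C@@H]2C(CC(OCc3ccccc3)C(C)=O)C(=O)C[C@@H]([C@H](O[C@@H]6C[C@H](C)CC[C@H]6C(C)C)O5)[C@H]2C5=O)ccc1OCc1ccccc1
A3 | alternative 2 | 5-(benzyloxy)-2-{[(tert-butyldimethylsilyl)oxy]methyl}-6-methoxy-1H-indene | C1=C(CO[Si](C)(C)C(C)(C)C)Cc2cc(OC)c(OCc3ccccc3)cc12
A4 | alternative 2 | exo-ester cyclopropa-fused indane | CCOC(=O)[C@H]1[C@@H]2c3cc(OCc4ccccc4)c(OC)cc3C[C@]12CO[Si](C)(C)C(C)(C)C
A5 | alternative 3 | (4R)-4-{[4-(benzyloxy)-2-{hydroxy[3-methoxy-4-(triisopropylsilyloxy)phenyl]methyl}-5-methoxyphenyl]methyl}dihydrofuran-2(3H)-one, both carbinol epimers | COc1cc(C(O)c2cc(OCc3ccccc3)c(OC)cc2C[C@H]2COC(=O)C2)ccc1O[Si](C(C)C)(C(C)C)C(C)C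
A6 | alternative 3 | 1-aryltetralin cis-fused lactone with the carbonyl on C2 | COc1cc([C@@H]2c3cc(OCc4ccccc4)c(OC)cc3C[C@@H](CO5)[C@H]2C5=O)ccc1O
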